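**Retrosynthetic overview**

1. Numbering: ring C1 (C=O), C2=C3, C4 (OMe), C5, C6 (quaternary, allyl), side chain C7 (CHMe) and C8 (CH(OAc)Ar). The strategy rests on two facts: C8 is a benzylic acetoxy carbon, so it can be introduced as an acyloxocarbenium ion, and the C1 carbonyl is the direct neighbour of C6, so a C1 carbinol can hand its allyl group to C6 as it becomes the ketone.
2. Last disconnection: C2=C3, by Saegusa–Ito desaturation of 2,3-dihydromegaphone acetate 14 (C2 is the only enolisable position).
3. Key disconnection: C7–C8 and allyl–C6 in one operation, leading back to the (E)-ethylidene carbinol silyl ether 9 and the acylal 11 (Prins addition ended by a 1,2-allyl shift).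
4. 9 comes from the (S,E)-enone 6 by catalyst-controlled allylation (sets C1) and silylation; 6 comes from 4-methoxycyclohexanone by chiral-base aldol addition to acetaldehyde and dehydration (sets C4).
5. No ring is formed: the cyclohexane ring is that of 1 and the arene that of 10.

Key step: step 6

Assumption: the senses of induction of lithium (R,R)-bis(1-phenylethyl)amide (step 1, taken over from 4-tert-butylcyclohexanone) and of the Ti(OiPr)4/(S)-1,1'-bi-2-naphthol catalyst (step 3) are as written; if either is reversed, the antipodal amine or (R)-1,1'-bi-2-naphthol is used and nothing else changes.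

**Route**

Step 1
Reactants: 1 4-methoxycyclohexanone; 2 acetaldehyde
Product: 4 (4S)-2-(1-hydroxyethyl)-4-methoxycyclohexan-1-one (epimer mixture at C2 and at the carbinol carbon), via lithium (S)-4-methoxycyclohex-1-en-1-olate 3 (not isolated)
Conditions: (R,R)-bis(1-phenylethyl)amine·HCl, n-BuLi (2 equiv), THF, −78 °C; 1 added slowly; then MeCHO, −78 °C; aq NH4Cl
Reagents that add atoms: none
Why: Enantioselective deprotonation of the prochiral ketone by the chiral lithium amide–LiCl aggregate chooses one of the two enantiotopic α-methylene groups and so makes C4 stereogenic (S), and the lithium enolate then undergoes an ordinary aldol addition to acetaldehyde whose two further centres are erased in step 2.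

Step 2
Reactants: 4 (4S)-2-(1-hydroxyethyl)-4-methoxycyclohexan-1-one
Product: 6 (2E,4S)-2-ethylidene-4-methoxycyclohexan-1-one, via mesylate 5 (not isolated)
Conditions: MsCl, Et3N, CH2Cl2, 0 °C; then DBU, rt
Reagents that add atoms: methanesulfonyl chloride, CS(=O)(=O)Cl (its atoms are present in 5 only and leave again as methanesulfonate)
Why: E1cB elimination of the β-mesyloxy ketone should give the conjugated exocyclic enone as the thermodynamically preferred (E)-isomer (methyl anti to the carbonyl), while C4, which is not acidified, is untouched.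

Step 3
Reactants: 6 (2E,4S)-2-ethylidene-4-methoxycyclohexan-1-one; 7 tetraallylstannane
Product: 8 (1S,2E,4S)-2-ethylidene-4-methoxy-1-(prop-2-en-1-yl)cyclohexan-1-ol
Conditions: Ti(OiPr)4 (30 mol %), (S)-1,1'-bi-2-naphthol (30 mol %), iPrOH (20 equiv), CH2Cl2, rt
Reagents that add atoms: none
Why: Catalytic enantioface-selective 1,2-allylation of a ketone by an allylstannane (a reaction type established for α-substituted cyclic enones) sets C1 under catalyst control, which is needed because the remote C4 centre gives no useful bias, so allyl is placed trans to the methoxy group; the C1 epimer, which also collects the minor enantiomer of 6, is removed by chromatography.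

Step 4
Reactants: 8 (1S,2E,4S)-2-ethylidene-4-methoxy-1-(prop-2-en-1-yl)cyclohexan-1-ol
Product: 9 triethyl{[(1S,2E,4S)-2-ethylidene-4-methoxy-1-(prop-2-en-1-yl)cyclohexyl]oxy}silane
Conditions: Et3SiOTf, 2,6-lutidine, CH2Cl2, −78 → 0 °C
Reagents that add atoms: triethylsilyl trifluoromethanesulfonate, CC[Si](CC)(CC)OS(=O)(=O)C(F)(F)F
Why: Silylation of a hindered tertiary alcohol with a silyl triflate and a hindered pyridine base is routine and touches no stereocentre.

Step 5
Reactants: 10 3,4,5-trimethoxybenzaldehyde
Product: 11 (3,4,5-trimethoxyphenyl)methylene diacetate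
Conditions: Ac2O, H2SO4 (cat.), 0 °C → rt
Reagents that add atoms: acetic anhydride, CC(=O)OC(C)=O
Why: Acid-catalysed acylal formation, the addition of acetic anhydride across the carbonyl group of a non-enolisable aldehyde, creates no stereocentre.

Step 6
Reactants: 9 triethyl{[(1S,2E,4S)-2-ethylidene-4-methoxy-1-(prop-2-en-1-yl)cyclohexyl]oxy}silane; 11 (3,4,5-trimethoxyphenyl)methylene diacetate
Product: 14 (1R,2S)-2-[(1R,5S)-5-methoxy-2-oxo-1-(prop-2-en-1-yl)cyclohexyl]-1-(3,4,5-trimethoxyphenyl)propyl acetate (2,3-dihydromegaphone acetate), via acyloxocarbenium triflate 12 (not isolated), via O-triethylsilyl oxocarbenium triflate 13 (not isolated)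
Conditions: Et3SiOTf (20 mol %), 2,6-di-tert-butyl-4-methylpyridine (30 mol %), 11 (1.2 equiv), CH2Cl2, −78 → −40 °C; Et3N, then aq NaHCO3 at −78 °C
Reagents that add atoms: none
Why: Proposed new method: Et3SiOTf takes one acetate from 11 as Et3SiOAc to give the acyloxocarbenium ion 12, which the trisubstituted C6=C7 alkene of 9 attacks through C7 (Markovnikov, positive charge building at C6), while the C1–allyl bond, axial and parallel to the developing empty orbital in the reacting chair (silyloxy group in the alkene plane, methoxy axial), shifts to C6 and the silyloxy carbon becomes the O-silyl oxocarbenium ion 13, from which triflate removes the silyl group to give the ketone and return the catalyst. The closest known reactions are pinacol-terminated Prins reactions of alkenyl carbinol silyl ethers with tethered acetals and the Lewis-acid additions of allylsilanes or enol silanes to acylals that give homoallylic acetates directly; new here are the intermolecular union with an unactivated alkene and the 1,2-shift of an allyl group in an unstrained ring. No ring is closed. C6 (R) follows from the suprafacial shift of the allyl group on the face it holds at C1 (trans to the methoxy group) and C7 (S) from the (E)-geometry with the electrophile entering anti to the migrating bond. C8 (R) should follow from an open transition state in which the aryl group points away from C6, the C8 hydrogen takes the quadrant over C1 that the in-plane triethylsilyloxy group screens and the acyloxonium oxygen lies on the C5 side, so that the Re face of 12 meets the Si face of C7 (7,8-syn); this is the least secure of the three centres. The step needs reaction at the ethylidene and not at the allyl alkene (secured by the much higher nucleophilicity of the trisubstituted alkene), allyl shift in preference to C2 migration or proton loss (secured by the anti-periplanar axial allyl bond and the push of the oxygen), and survival of the tertiary allylic silyl ether and of the benzylic acetate (low temperature, hindered base, substoichiometric silyl triflate).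

Step 7
Reactants: 14 2,3-dihydromegaphone acetate
Product: 15 (1R,2S)-2-[(1R,5S)-5-methoxy-1-(prop-2-en-1-yl)-2-(trimethylsilyloxy)cyclohex-2-en-1-yl]-1-(3,4,5-trimethoxyphenyl)propyl acetate
Conditions: Me3SiOTf, Et3N, CH2Cl2, −20 → 0 °C
Reagents that add atoms: trimethylsilyl trifluoromethanesulfonate, C[Si](C)(C)OS(=O)(=O)C(F)(F)F
Why: Soft enolisation of the ketone can only occur toward C2 because C6 is quaternary, the amine-buffered silyl triflate should leave the less acidic acetate and the benzylic C–O bond alone, and no stereocentre is affected.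

Step 8
Reactants: 15 trimethylsilyl enol ether of 14
Product: 16 (1R,2S)-2-[(1R,5R)-5-methoxy-2-oxo-1-(prop-2-en-1-yl)cyclohex-3-en-1-yl]-1-(3,4,5-trimethoxyphenyl)propyl acetate (megaphone acetate)
Conditions: Pd(OAc)2 (1.1 equiv), MeCN, rt
Reagents that add atoms: none
Why: Saegusa–Ito oxidation, in which palladation of the silyl enol ether at C2 and syn β-hydride elimination of H-3 give the C2=C3 enone, uses the regiochemistry fixed in step 7 and leaves C4, C6, C7 and C8 unchanged (the descriptor at C4 changes from S to R only because the ring priorities change).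

**Compound list**

1 | 4-methoxycyclohexanone | COC1CCC(=O)CC1 | starting material
2 | acetaldehyde | CC=O | starting material
3 | lithium (S)-4-methoxycyclohex-1-en-1-olate (formed in the flask) | [Li]OC1=CC[C@@H](OC)CC1 | intermediate
4 | (4S)-2-(1-hydroxyethyl)-4-methoxycyclohexan-1-one, epimer mixture at C2 and the carbinol carbon | CC(O)C1C[C@@H](OC)CCC1=O | intermediate
5 | (4S)-4-methoxy-2-[1-(methylsulfonyloxy)ethyl]cyclohexan-1-one (formed in the flask) | CC(OS(C)(=O)=O)C1C[C@@H](OC)CCC1=O | intermediate
6 | (2E,4S)-2-ethylidene-4-methoxycyclohexan-1-one | C/C=C1\C[C@@H](OC)CCC1=O | intermediate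
7 | tetraallylstannane | C=CC[Sn](CC=C)(CC=C)CC=C | starting material
8 | (1S,2E,4S)-2-ethylidene-4-methoxy-1-(prop-2-en-1-yl)cyclohexan-1-ol (allyl trans to methoxy) | C=CC[C@@]1(O)CC[C@H](OC)C/C1=C\C | intermediate
9 | triethyl{[(1S,2E,4S)-2-ethylidene-4-methoxy-1-(prop-2-en-1-yl)cyclohexyl]oxy}silane | C=CC[C@@]1(O[Si](CC)(CC)CC)CC[C@H](OC)C/C1=C\C | intermediate
10 | 3,4,5-trimethoxybenzaldehyde | COc1cc(C=O)cc(OC)c1OC | starting material
11 | (3,4,5-trimethoxyphenyl)methylene diacetate | CC(=O)OC(OC(C)=O)c1cc(OC)c(OC)c(OC)c1 | intermediate
12 | acetoxy(3,4,5-trimethoxyphenyl)methylium triflate, the acyloxocarbenium ion pair (formed in the flask) | CC(=O)[O+]=Cc1cc(OC)c(OC)c(OC)c1.[O-]S(=O)(=O)C(F)(F)F | intermediate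
13 | O-triethylsilyl oxocarbenium triflate of 14 (formed in the flask) | C=CC[C@]1([C@H](C)[C@@H](OC(C)=O)c2cc(OC)c(OC)c(OC)c2)C[C@@H](OC)CCC1=[O+][Si](CC)(CC)CC.[O-]S(=O)(=O)C(F)(F)F | intermediate
14 | (1R,2S)-2-[(1R,5S)-5-methoxy-2-oxo-1-(prop-2-en-1-yl)cyclohexyl]-1-(3,4,5-trimethoxyphenyl)propyl acetate (2,3-dihydromegaphone acetate) | C=CC[C@]1([C@H](C)[C@@H](OC(C)=O)c2cc(OC)c(OC)c(OC)c2)C[C@@H](OC)CCC1=O | intermediate
15 | (1R,2S)-2-[(1R,5S)-5-methoxy-1-(prop-2-en-1-yl)-2-(trimethylsilyloxy)cyclohex-2-en-1-yl]-1-(3,4,5-trimethoxyphenyl)propyl acetate | C=CC[C@]1([C@H](C)[C@@H](OC(C)=O)c2cc(OC)c(OC)c(OC)c2)C[C@@H](OC)CC=C1O[Si](C)(C)C | intermediate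
16 | megaphone acetate, (1R,2S)-2-[(1R,5R)-5-methoxy-2-oxo-1-(prop-2-en-1-yl)cyclohex-3-en-1-yl]-1-(3,4,5-trimethoxyphenyl)propyl acetate | C=CC[C@]1([C@H](C)[C@@H](OC(C)=O)c2cc(OC)c(OC)c(OC)c2)C[C@@H](OC)C=CC1=O | target

**Count**

Total steps: 8. Longest linear sequence: 7 (steps 1–4 and 6–8; step 5 is the one-step side branch).

**Steps most likely to fail**

Step 6 (proposed new method).
- What may go wrong: ionisation of the tertiary allylic silyl ether before the C–C bond is made; proton loss or migration of C2 from the C6 cation in place of the allyl shift; attack on the wrong face of the acyloxocarbenium ion, giving the C8 epimer.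
- Fallback, known chemistry only, from enone 6 back to 14: conjugate addition of 2-lithio-1,3-dithiane to 6 in THF/HMPA at −78 °C makes the C7–C8 bond and gives lithium (4S)-2-[(1S)-1-(1,3-dithian-2-yl)ethyl]-4-methoxycyclohex-1-en-1-olate F1. This enolate is trapped in the same flask with allyl bromide to give (2R,4S)-2-[(1S)-1-(1,3-dithian-2-yl)ethyl]-4-methoxy-2-(prop-2-en-1-yl)cyclohexan-1-one F2.
- The allyl halide should enter anti to the dithianyl group of the enolate rotamer that minimises allylic 1,3-strain (C7–H eclipsing C1–O), which is the C6/C7 relationship of the target. C7 itself is formed without control from the remote C4 centre, so the isomer with both centres inverted has to be removed by chromatography.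
- Hydrolysis of the dithiane (MeI, CaCO3, aqueous MeCN) gives (2S)-2-[(1R,5S)-5-methoxy-2-oxo-1-(prop-2-en-1-yl)cyclohexyl]propanal F3. Felkin–Anh addition of (3,4,5-trimethoxyphenyl)magnesium bromide at −78 °C, anti to the quaternary C6 and selective for the aldehyde over the hindered ketone, should give the 7,8-syn alcohol (2R,4S)-2-[(1R,2S)-1-hydroxy-1-(3,4,5-trimethoxyphenyl)propan-2-yl]-4-methoxy-2-(prop-2-en-1-yl)cyclohexan-1-one F4 (2,3-dihydromegaphone). Acetylation (Ac2O, pyridine, DMAP) returns to 14.

Step 3.
- What may go wrong: slow turnover of the hindered exocyclic enone on the titanium catalyst, or facial selectivity at C1 too low to place allyl trans to the methoxy group.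
- Fallback, from 6 back to 8: catalyst control is given up for separation. Allylmagnesium bromide with CeCl3 in THF at −78 °C adds 1,2 to 6 without facial preference and should give 8 together with its C1 epimer, (1R,2E,4S)-2-ethylidene-4-methoxy-1-(prop-2-en-1-yl)cyclohexan-1-ol F5. The two tertiary alcohols have hydroxyl cis or trans to the methoxy group and are separated by chromatography; 8 then enters step 4.

Step 1.
- What may go wrong: loss of enantioselectivity, because the chair with axial methoxy delivers the opposite enolate and because enolate and ketone can exchange protons before the aldehyde arrives.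
- Fallback, from 1 and 2 back to 8: the desymmetrisation is dropped and step 3 is used as the resolving step. LiN(iPr)2 in THF at −78 °C converts 1 into racemic lithium 4-methoxycyclohex-1-en-1-olate F6, which with 2 gives racemic 2-(1-hydroxyethyl)-4-methoxycyclohexan-1-one F7. The conditions of step 2 lead through the racemic mesylate 4-methoxy-2-[1-(methylsulfonyloxy)ethyl]cyclohexan-1-one F8 to racemic (E)-2-ethylidene-4-methoxycyclohexan-1-one F9.
- In step 3 the catalyst should allylate both enantiomers of F9 on the same face of the carbonyl group: the (4S)-half gives 8 and the (4R)-half gives the diastereomer (1S,2E,4R)-2-ethylidene-4-methoxy-1-(prop-2-en-1-yl)cyclohexan-1-ol F10, which is removed by chromatography.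

Further compounds
F1 | step 6 | lithium (4S)-2-[(1S)-1-(1,3-dithian-2-yl)ethyl]-4-methoxycyclohex-1-en-1-olate | [Li]OC1=C([C@H](C)C2SCCCS2)C[C@@H](OC)CC1
F2 | step 6 | (2R,4S)-2-[(1S)-1-(1,3-dithian-2-yl)ethyl]-4-methoxy-2-(prop-2-en-1-yl)cyclohexan-1-one | C=CC[C@]1([C@H](C)C2SCCCS2)C[C@@H](OC)CCC1=O
F3 | step 6 | (2S)-2-[(1R,5S)-5-methoxy-2-oxo-1-(prop-2-en-1-yl)cyclohexyl]propanal | C=CC[C@]1([C@H](C)C=O)C[C@@H](OC)CCC1=O
F4 | step 6 | (2R,4S)-2-[(1R,2S)-1-hydroxy-1-(3,4,5-trimethoxyphenyl)propan-2-yl]-4-methoxy-2-(prop-2-en-1-yl)cyclohexan-1-one (2,3-dihydromegaphone) | C=CC[C@]1([C@H](C)[C@@H](O)c2cc(OC)c(OC)c(OC)c2)C[C@@H](OC)CCC1=O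
F5 | step 3 | (1R,2E,4S)-2-ethylidene-4-methoxy-1-(prop-2-en-1-yl)cyclohexan-1-ol | C=CC[C@]1(O)CC[C@H](OC)C/C1=C\C
F6 | step 1 | racemic lithium 4-methoxycyclohex-1-en-1-olate | [Li]OC1=CCC(OC)CC1
F7 | step 1 | racemic 2-(1-hydroxyethyl)-4-methoxycyclohexan-1-one | CC(O)C1CC(OC)CCC1=O
F8 | step 1 | racemic 4-methoxy-2-[1-(methylsulfonyloxy)ethyl]cyclohexan-1-one | CC(OS(C)(=O)=O)C1CC(OC)CCC1=O
F9 | step 1 | racemic (E)-2-ethylidene-4-methoxycyclohexan-1-one | C/C=C1\CC(OC)CCC1=O
F10 | step 1 | (1S,2E,4R)-2-ethylidene-4-methoxy-1-(prop-2-en-1-yl)cyclohexan-1-ol | C=CC[C@@]1(O)CC[C@@H](OC)C/C1=C\C
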